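Watch what stays put when c(substrate) changes with catalyst and gas held: the percent of target at a given time.

all flasks: gas phase 15 mM (held)
- Monday's: substrate 0.10 M; free catalyst 1 mM; run made earlier
- Thursday's: substrate 0.40 M; free catalyst 1 mM; run made earlier
- Wednesday's: substrate 0.20 M; free catalyst 0.50 mM; run made earlier
- flask: substrate 0.20 M; free catalyst 1.0 mM; time 12 min

- Monday's (time / min: target / %): 2.00: 5.9; 4.00: 9.6; 6.00: 13.8; 8.00: 17.4; 10.0: 22.9; 12.0: 25.6
- Thursday's (time / min: target / %): 1.00: 4.2; 1.50: 3.5; 2.50: 5.5; 4.00: 9.3; 8.00: 18.8; 12.0: 22.8
- Wednesday's (time / min: target / %): 1.00: 0.4; 3.00: 4.9; 6.00: 9.9; 8.00: 12.7; 12.0: 17.8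

(each reading ± 1 percentage point)

- how much target there is at 12 min, in percent of the substrate charged
- the change that raises the amount of target at 12 min, in percent of the substrate charged most ("none" if none brings more than 2 percentage points) (grey / teal / amber / none)
- amount of target at 12 min, in percent of the substrate charged, after grey

- at the start none of the gas phase is in solution

- grey: doubling the saturation concentration of gas phase, all else as stated
- teal: doubling the amount of free catalyst, all else as stated
- amber: doubling the transfer coefficient of the gas phase, all else as stated

At 8.00 min it reads 17.4% with c(substrate) 0.10 M and 18.8% with 0.40 M. At 12.0 min it reads 25.6% and 22.8%, the order reversed, with 1 percentage point of scatter per reading. So treat substrate as pseudo-first-order. Take ln(charged/left) over time from the last readings: Monday's run gives 0.0246 /min and Thursday's 0.0216 /min. Carry their mean, 0.0231 /min, the fractional rate, the share of remaining substrate turned over per minute.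

Can the gas keep up? The carried rate puts Thursday's run at about 9.24 mM/min at its start and this flask at about 4.62 mM/min, half of that, so expect little from amber.

Does catalyst count in full? Wednesday's run, with c(free catalyst) 0.50 mM, gives 0.0163 /min. The carried rate over this one reads 1.41, with the scatter of the readings on it, and the square root of two is 1.41, so take half order in catalyst.

My reckoning for this flask is 24.2%, and teal gives 32.4%. Assume first order in gas and grey doubles the fractional rate to give 42.6%, more than teal.

The forecast says 25.2%, slightly above mine, names grey and puts it at 43%, adding: “No run varied the gas, so its order is an assumption.”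

The flask gives 24.6%; grey gains 16 points and reaches 40.1%, teal gains 7.8 points, amber 0.61 points.

    gas phase ⇌ dissolved gas, rate k1*(csat - [dissolved gas]) (kL = 6.51 /min)
    substrate + dissolved gas + free catalyst → free catalyst + target (k = 23300 /M²/min)
    dissolved gas + free catalyst + target → free catalyst + over-reaction product (k = 9090 /M²/min)
    2 free catalyst ⇌ resting dimer, settled at all times (K = 65200 /M)
    free catalyst → spent catalyst (k = 0.313 /min)

In the flask, from 1.20 min to 12.0 min, in percent of the catalyst charged, the resting dimer, the catalyst's resting state, falls from 88.6% to 64.1% and spent catalyst climbs from 3.12% to 28.9%, while free catalyst moves from 8.24% to 7.01%. The 74% of substrate left in the flask at 12.0 min gives an average fractional rate of 0.0253 /min, against the carried 0.0231 /min. Left until 50 min, the same flask keeps 39% of its substrate, an average fractional rate of 0.0187 /min, lower than the carried value, with spent catalyst at 87.0%.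

The readings are calculated on assumed constants.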